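**Retrosynthetic overview**
1. The 2H-pyran ring is closed last: O1–C8a by intramolecular Pd C–O coupling of the (Z)-bromoaryl tertiary allylic alcohol 25, which leaves the C2 stereocentre untouched. 25 comes from Sonogashira coupling and Lindlar reduction of propargylic alcohol 18 with aryl iodide 23.
2. The C2 stereocentre of 18 comes from Sharpless epoxidation of (E)-allylic alcohol 15 and epoxy chloride → alkyne elimination. 15 comes from alkyne 13 by Negishi carboalumination and formaldehyde.
3. 13 comes from octalone 8 by epoxidation, Eschenmoser–Tanabe fragmentation and methylenation. The temporary enone ring serves only to set the secondary methyl trans to the quaternary methyl by equilibration.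
4. Key C–C bond (quaternary ring carbon–CH2): auxiliary-controlled Michael addition of the (S)-1-phenylethylamine imine of 2,6-dimethylcyclohexanone to methyl vinyl ketone.
5. Ring order: cyclohexane (bought) → temporary cyclohexenone (made, then cleaved) → arene (bought) → 2H-pyran (last).

Assumption: 2,6-dimethylcyclohexanone is bought as its cis/trans mixture, so 3, 5 and 6 are C6-epimer mixtures and 7 is a mixture at C8/C8a; their SMILES leave those centres open because they converge in step 3.

**Route**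

Step 1
Reactants: 1 2,6-dimethylcyclohexan-1-one; 2 (S)-1-phenylethylamine
Product: 3 N-[(1S)-1-phenylethyl]-2,6-dimethylcyclohexan-1-imine
Conditions: cat. p-TsOH, toluene, reflux, Dean–Stark
Reagents that add atoms: none
Why: Acid-catalysed imine condensation with azeotropic water removal gives the chiral imine, which equilibrates with its secondary enamine tautomers.

Step 2
Reactants: 3 N-[(1S)-1-phenylethyl]-2,6-dimethylcyclohexan-1-imine; 4 methyl vinyl ketone
Product: 6 (2R)-2,6-dimethyl-2-(3-oxobutyl)cyclohexan-1-one, via Michael adduct imine 5 (not isolated)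
Conditions: THF, rt→40 °C, 3–5 d; then 20% aq. AcOH, rt
Reagents that add atoms: water (O)
Why: Deracemising Michael addition of the chiral imine (d'Angelo, aza-ene-type transition state): the more substituted secondary enamine adds to the enone on the face away from the auxiliary phenyl, so the (S)-amine sets the quaternary centre R (≥90% ee expected), and mild hydrolysis releases the diketone and the amine.

Step 3
Reactants: 6 (2R)-2,6-dimethyl-2-(3-oxobutyl)cyclohexan-1-one
Product: 8 (4aR,8R)-4a,8-dimethyl-4,4a,5,6,7,8-hexahydronaphthalen-2(3H)-one, via bicyclic ketol 7 (not isolated)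
Conditions: NaOMe, MeOH, reflux; chromatography (minor C8 epimer re-equilibrated)
Reagents that add atoms: none
Why: Intramolecular aldol condensation (second stage of a Robinson annulation) closes the enone ring, and C8, now epimerisable through the extended dienolate, settles with its methyl equatorial and trans to the axial angular methyl, as in 6α-methyl-Δ4-3-keto steroids.

Step 4
Reactants: 8 (4aR,8R)-4a,8-dimethyl-4,4a,5,6,7,8-hexahydronaphthalen-2(3H)-one
Product: 9 (1S,4aR,8R,8aS)-1,8a-epoxy-4a,8-dimethyloctahydronaphthalen-2(1H)-one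
Conditions: 30% H2O2, aq. NaOH, MeOH, 0 °C→rt
Reagents that add atoms: hydrogen peroxide (OO)
Why: Weitz–Scheffer nucleophilic epoxidation of the enone; the epoxide configuration is irrelevant because both epoxide carbons are destroyed in the next step, and C8 is no longer acidic afterwards.

Step 5
Reactants: 9 (1S,4aR,8R,8aS)-1,8a-epoxy-4a,8-dimethyloctahydronaphthalen-2(1H)-one; 10 4-methylbenzenesulfonohydrazide
Product: 12 (2R,6R)-2-(but-3-yn-1-yl)-2,6-dimethylcyclohexan-1-one, via epoxy tosylhydrazone 11 (not isolated)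
Conditions: AcOH/CH2Cl2 1:1, −20 °C→rt
Reagents that add atoms: none
Why: Eschenmoser–Tanabe fragmentation: the epoxy tosylhydrazone cleaves the C1–C8a bond with loss of N2 and sulfinate, giving the ring ketone and a terminal alkyne under weakly acidic, cold conditions that do not epimerise the α-methyl centre.

Step 6
Reactants: 12 (2R,6R)-2-(but-3-yn-1-yl)-2,6-dimethylcyclohexan-1-one
Product: 13 (1R,3R)-1-(but-3-yn-1-yl)-1,3-dimethyl-2-methylidenecyclohexane
Conditions: Zn/CH2Br2/TiCl4 (Lombardo reagent), THF–CH2Cl2, 0 °C→rt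
Reagents that add atoms: dibromomethane (BrCBr)
Why: Takai–Lombardo methylenation is non-basic, so the hindered enolisable ketone is converted to the exocyclic alkene without epimerising the adjacent CH(CH3) centre and without touching the alkyne.

Step 7
Reactants: 13 (1R,3R)-1-(but-3-yn-1-yl)-1,3-dimethyl-2-methylidenecyclohexane
Product: 15 (2E)-5-[(1R,3R)-1,3-dimethyl-2-methylidenecyclohexyl]-3-methylpent-2-en-1-ol, via alkenyldimethylalane 14 (not isolated)
Conditions: AlMe3, Cp2ZrCl2 (25 mol%), CH2Cl2, rt; evaporate; n-BuLi, THF/hexane, −78 °C; (CH2O)n, →rt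
Reagents that add atoms: trimethylaluminium (C[Al](C)C); formaldehyde from paraformaldehyde (C=O)
Why: Negishi Zr-catalysed syn-carboalumination puts methyl on the internal alkyne carbon, and the alkenyl aluminate traps formaldehyde with retention to give the pure (E)-trisubstituted allylic alcohol; the hindered 1,1-disubstituted alkene is inert.

Step 8
Reactants: 15 (2E)-5-[(1R,3R)-1,3-dimethyl-2-methylidenecyclohexyl]-3-methylpent-2-en-1-ol
Product: 16 [(2S,3S)-3-{2-[(1R,3R)-1,3-dimethyl-2-methylidenecyclohexyl]ethyl}-3-methyloxiran-2-yl]methanol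
Conditions: Ti(OiPr)4 (10 mol%), L-(+)-DET, t-BuOOH, 4 Å MS, CH2Cl2, −20 °C
Reagents that add atoms: tert-butyl hydroperoxide (CC(C)(C)OO)
Why: Katsuki–Sharpless asymmetric epoxidation is reagent-controlled (L-(+)-tartrate gives the 2S,3S epoxide, as with geraniol), which fixes the future chromene C2 as S, and the Ti/TBHP system only epoxidises the allylic alcohol alkene.

Step 9
Reactants: 16 [(2S,3S)-3-{2-[(1R,3R)-1,3-dimethyl-2-methylidenecyclohexyl]ethyl}-3-methyloxiran-2-yl]methanol
Product: 17 (2R,3S)-2-(chloromethyl)-3-{2-[(1R,3R)-1,3-dimethyl-2-methylidenecyclohexyl]ethyl}-3-methyloxirane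
Conditions: PPh3, CCl4, NaHCO3, reflux
Reagents that add atoms: tetrachloromethane (ClC(Cl)(Cl)Cl)
Why: Appel chlorination converts the primary alcohol to the chloride under neutral conditions that leave the epoxide and its two stereocentres intact (the C2 descriptor changes only through CIP priority).

Step 10
Reactants: 17 (2R,3S)-2-(chloromethyl)-3-{2-[(1R,3R)-1,3-dimethyl-2-methylidenecyclohexyl]ethyl}-3-methyloxirane
Product: 18 (3S)-5-[(1R,3R)-1,3-dimethyl-2-methylidenecyclohexyl]-3-methylpent-1-yn-3-ol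
Conditions: n-BuLi (3.5 equiv), THF, −40→−20 °C; H2O
Reagents that add atoms: none
Why: Base-induced double elimination of a 2,3-epoxy chloride (Yadav–Takano propargylic alcohol synthesis): deprotonation next to chlorine opens the epoxide and a second elimination of HCl gives the alkyne, while the C3–O bond is never broken, so the tertiary carbinol keeps its S configuration.

Step 11
Reactants: 19 5-bromo-2,4-dimethoxybenzaldehyde
Product: 21 5-bromo-2,4-dimethoxyphenol, via aryl formate 20 (not isolated)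
Conditions: mCPBA, CH2Cl2, 0 °C→rt; then K2CO3 (cat.), MeOH, rt
Reagents that add atoms: 3-chloroperoxybenzoic acid (OOC(=O)c1cccc(Cl)c1)
Why: Baeyer–Villiger (Dakin-type) oxidation with migration of the electron-rich aryl group gives the formate, which methanolysis converts to the phenol.

Step 12
Reactants: 21 5-bromo-2,4-dimethoxyphenol
Product: 22 3-bromo-2-iodo-4,6-dimethoxyphenol
Conditions: I2, NaHCO3, THF/H2O, 0 °C→rt
Reagents that add atoms: iodine (II)
Why: Electrophilic aromatic iodination of the phenoxide goes to the only free ortho position, since the other free carbon (between the two methoxy groups) is meta to the phenoxide oxygen.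

Step 13
Reactants: 22 3-bromo-2-iodo-4,6-dimethoxyphenol
Product: 23 (3-bromo-2-iodo-4,6-dimethoxyphenoxy)tri(propan-2-yl)silane
Conditions: TIPSOTf, 2,6-lutidine, CH2Cl2, 0 °C→rt
Reagents that add atoms: triisopropylsilyl trifluoromethanesulfonate (CC(C)[Si](OS(=O)(=O)C(F)(F)F)(C(C)C)C(C)C)
Why: Silyl protection of the phenol prevents benzofuran formation in the Sonogashira step and gives an ether stable to amine and carbonate bases but cleaved by fluoride.

Step 14
Reactants: 18 (3S)-5-[(1R,3R)-1,3-dimethyl-2-methylidenecyclohexyl]-3-methylpent-1-yn-3-ol; 23 (3-bromo-2-iodo-4,6-dimethoxyphenoxy)tri(propan-2-yl)silane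
Product: 24 (3S)-1-[2-bromo-3,5-dimethoxy-6-(triisopropylsilyloxy)phenyl]-5-[(1R,3R)-1,3-dimethyl-2-methylidenecyclohexyl]-3-methylpent-1-yn-3-ol
Conditions: PdCl2(PPh3)2 (5 mol%), CuI (10 mol%), Et3N/THF, 50 °C, degassed
Reagents that add atoms: none
Why: Sonogashira coupling occurs at the C–I bond in preference to C–Br and tolerates the free tertiary propargylic alcohol.

Step 15
Reactants: 24 (3S)-1-[2-bromo-3,5-dimethoxy-6-(triisopropylsilyloxy)phenyl]-5-[(1R,3R)-1,3-dimethyl-2-methylidenecyclohexyl]-3-methylpent-1-yn-3-ol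
Product: 25 (1Z,3S)-1-[2-bromo-3,5-dimethoxy-6-(triisopropylsilyloxy)phenyl]-5-[(1R,3R)-1,3-dimethyl-2-methylidenecyclohexyl]-3-methylpent-1-en-3-ol
Conditions: H2 (1 atm), Lindlar catalyst, quinoline, EtOAc, rt
Reagents that add atoms: none
Why: Lindlar syn-semihydrogenation gives the (Z)-alkene needed to bring the tertiary hydroxyl next to the aryl bromide, and the poisoned catalyst spares the hindered exocyclic alkene and the C–Br bond.

Step 16
Reactants: 25 (1Z,3S)-1-[2-bromo-3,5-dimethoxy-6-(triisopropylsilyloxy)phenyl]-5-[(1R,3R)-1,3-dimethyl-2-methylidenecyclohexyl]-3-methylpent-1-en-3-ol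
Product: 26 (2S)-2-{2-[(1R,3R)-1,3-dimethyl-2-methylidenecyclohexyl]ethyl}-6,8-dimethoxy-2-methyl-5-(triisopropylsilyloxy)-2H-chromene
Conditions: Pd(OAc)2 (5 mol%), t-BuXPhos (10 mol%), Cs2CO3, toluene, 80 °C
Reagents that add atoms: none
Why: Buchwald-type Pd-catalysed intramolecular C–O coupling forms the aryl–oxygen bond in a six-membered ring; the tertiary alkoxide has no β-hydrogen and its C–O bond is never broken, so C2 stays S.

Step 17
Reactants: 26 (2S)-2-{2-[(1R,3R)-1,3-dimethyl-2-methylidenecyclohexyl]ethyl}-6,8-dimethoxy-2-methyl-5-(triisopropylsilyloxy)-2H-chromene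
Product: 27 metachromin B, (2S)-2-{2-[(1R,3R)-1,3-dimethyl-2-methylidenecyclohexyl]ethyl}-6,8-dimethoxy-2-methyl-2H-chromen-5-ol
Conditions: TBAF, THF, 0 °C, dark
Reagents that add atoms: none
Why: Fluoride-mediated silyl ether cleavage frees the phenol under cold, non-acidic conditions that leave the acid- and light-sensitive 2H-chromene and the exocyclic alkene untouched.

**Compound list**
1 | 2,6-dimethylcyclohexan-1-one (cis/trans mixture) | CC1CCCC(C)C1=O | starting material
2 | (S)-1-phenylethylamine | C[C@H](N)c1ccccc1 | starting material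
3 | N-[(1S)-1-phenylethyl]-2,6-dimethylcyclohexan-1-imine (ring methyls cis/trans) | CC1CCCC(C)C1=N[C@@H](C)c1ccccc1 | intermediate
4 | methyl vinyl ketone (but-3-en-2-one) | C=CC(C)=O | starting material
5 | 4-[(1R)-1,3-dimethyl-2-{[(1S)-1-phenylethyl]imino}cyclohexyl]butan-2-one (C3 epimers) | CC(=O)CC[C@@]1(C)CCCC(C)C1=N[C@@H](C)c1ccccc1 | intermediate (not isolated)
6 | (2R)-2,6-dimethyl-2-(3-oxobutyl)cyclohexan-1-one (C6 epimers) | CC(=O)CC[C@@]1(C)CCCC(C)C1=O | intermediate
7 | (4aR)-8a-hydroxy-4a,8-dimethyloctahydronaphthalen-2(1H)-one (C8/C8a mixture) | CC1CCC[C@]2(C)CCC(=O)CC12O | intermediate (not isolated)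
8 | (4aR,8R)-4a,8-dimethyl-4,4a,5,6,7,8-hexahydronaphthalen-2(3H)-one (methyls trans) | C[C@@H]1CCC[C@]2(C)CCC(=O)C=C12 | intermediate
9 | (1S,4aR,8R,8aS)-1,8a-epoxy-4a,8-dimethyloctahydronaphthalen-2(1H)-one (epoxide cis to the angular methyl; the other epoxide isomer also forms and gives the same 12) | C[C@@H]1CCC[C@]2(C)CCC(=O)[C@H]3O[C@@]123 | intermediate
10 | 4-methylbenzenesulfonohydrazide | Cc1ccc(S(=O)(=O)NN)cc1 | starting material
11 | tosylhydrazone of 9 at C2 | C[C@@H]1CCC[C@]2(C)CCC(=NNS(=O)(=O)c4ccc(C)cc4)[C@H]3O[C@@]123 | intermediate (not isolated)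
12 | (2R,6R)-2-(but-3-yn-1-yl)-2,6-dimethylcyclohexan-1-one | O=C1[C@H](C)CCC[C@]1(C)CCC#C | intermediate
13 | (1R,3R)-1-(but-3-yn-1-yl)-1,3-dimethyl-2-methylidenecyclohexane | C=C1[C@H](C)CCC[C@]1(C)CCC#C | intermediate
14 | dimethyl{(1E)-4-[(1R,3R)-1,3-dimethyl-2-methylidenecyclohexyl]-2-methylbut-1-en-1-yl}alumane | C=C1[C@H](C)CCC[C@]1(C)CC/C(C)=C/[Al](C)C | intermediate (not isolated)
15 | (2E)-5-[(1R,3R)-1,3-dimethyl-2-methylidenecyclohexyl]-3-methylpent-2-en-1-ol | C=C1[C@H](C)CCC[C@]1(C)CC/C(C)=C/CO | intermediate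
16 | [(2S,3S)-3-{2-[(1R,3R)-1,3-dimethyl-2-methylidenecyclohexyl]ethyl}-3-methyloxiran-2-yl]methanol | C=C1[C@H](C)CCC[C@]1(C)CC[C@]2(C)O[C@H]2CO | intermediate
17 | (2R,3S)-2-(chloromethyl)-3-{2-[(1R,3R)-1,3-dimethyl-2-methylidenecyclohexyl]ethyl}-3-methyloxirane | C=C1[C@H](C)CCC[C@]1(C)CC[C@]2(C)O[C@H]2CCl | intermediate
18 | (3S)-5-[(1R,3R)-1,3-dimethyl-2-methylidenecyclohexyl]-3-methylpent-1-yn-3-ol | C=C1[C@H](C)CCC[C@]1(C)CC[C@@](O)(C)C#C | intermediate
19 | 5-bromo-2,4-dimethoxybenzaldehyde | O=Cc1cc(Br)c(OC)cc1OC | starting material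
20 | 5-bromo-2,4-dimethoxyphenyl formate | O=COc1cc(Br)c(OC)cc1OC | intermediate (not isolated)
21 | 5-bromo-2,4-dimethoxyphenol | Oc1cc(Br)c(OC)cc1OC | intermediate
22 | 3-bromo-2-iodo-4,6-dimethoxyphenol | Oc1c(I)c(Br)c(OC)cc1OC | intermediate
23 | (3-bromo-2-iodo-4,6-dimethoxyphenoxy)tri(propan-2-yl)silane | CC(C)[Si](Oc1c(I)c(Br)c(OC)cc1OC)(C(C)C)C(C)C | intermediate
24 | (3S)-1-[2-bromo-3,5-dimethoxy-6-(triisopropylsilyloxy)phenyl]-5-[(1R,3R)-1,3-dimethyl-2-methylidenecyclohexyl]-3-methylpent-1-yn-3-ol | C=C1[C@H](C)CCC[C@]1(C)CC[C@@](O)(C)C#Cc1c(Br)c(OC)cc(OC)c1O[Si](C(C)C)(C(C)C)C(C)C | intermediate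
25 | (1Z,3S)-1-[2-bromo-3,5-dimethoxy-6-(triisopropylsilyloxy)phenyl]-5-[(1R,3R)-1,3-dimethyl-2-methylidenecyclohexyl]-3-methylpent-1-en-3-ol | C=C1[C@H](C)CCC[C@]1(C)CC[C@@](O)(C)/C=C\c1c(Br)c(OC)cc(OC)c1O[Si](C(C)C)(C(C)C)C(C)C | intermediate
26 | (2S)-2-{2-[(1R,3R)-1,3-dimethyl-2-methylidenecyclohexyl]ethyl}-6,8-dimethoxy-2-methyl-5-(triisopropylsilyloxy)-2H-chromene | C=C1[C@H](C)CCC[C@]1(C)CC[C@@]1(C)C=Cc2c(O[Si](C(C)C)(C(C)C)C(C)C)c(OC)cc(OC)c2O1 | intermediate
27 | metachromin B, (2S)-2-{2-[(1R,3R)-1,3-dimethyl-2-methylidenecyclohexyl]ethyl}-6,8-dimethoxy-2-methyl-2H-chromen-5-ol | C=C1[C@H](C)CCC[C@]1(C)CC[C@@]1(C)C=Cc2c(O)c(OC)cc(OC)c2O1 | target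

**Totals and risks**
Total steps: 17. Longest linear sequence: 14 (steps 1–10, then 14–17); the arene branch is 3 steps (11–13).

Most likely to fail:

Step 4. The enone β-carbon is fully substituted and flanked by a quaternary and a tertiary carbon, so hydroperoxide addition may stall. The fallback sets out from 8 and comes back at 13, bypassing steps 4–6. Ozonolysis of 8 with oxidative work-up (O3, EtOAc/AcOH, −20 °C; then H2O2) cleaves the enone, with loss of C1 as formic acid, to 3-[(1R,3R)-1,3-dimethyl-2-oxocyclohexyl]propanoic acid F1. TMSCHN2 in MeOH/toluene gives methyl 3-[(1R,3R)-1,3-dimethyl-2-oxocyclohexyl]propanoate F2. Lombardo methylenation as in step 6 gives methyl 3-[(1R,3R)-1,3-dimethyl-2-methylidenecyclohexyl]propanoate F3. DIBAL-H (CH2Cl2, −78 °C) gives 3-[(1R,3R)-1,3-dimethyl-2-methylidenecyclohexyl]propanal F4. Ohira–Bestmann homologation (dimethyl (1-diazo-2-oxopropyl)phosphonate, K2CO3, MeOH) then gives 13.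

Step 6. The 2,2,6-trisubstituted ketone is very hindered, and any epimerisation of the α-methyl centre erodes the ring stereochemistry. The fallback sets out from 12 and comes back at 13. Excess TMSCH2Li/CeCl3 (THF, −78 °C; the first equivalent is consumed by the alkyne C–H) adds to the ketone without enolisation to give (2R,6R)-2-(but-3-yn-1-yl)-2,6-dimethyl-1-[(trimethylsilyl)methyl]cyclohexan-1-ol F5. KH in THF then effects Peterson elimination to 13.

Step 16. The aryl bromide is electron-rich and flanked on both sides, so C–O reductive elimination from palladium may be slow or diverted. The fallback sets out from 25 and comes back at 26. Copper-catalysed halogen exchange (CuI, NaI, trans-N,N′-dimethylcyclohexane-1,2-diamine, dioxane, 110 °C) gives (1Z,3S)-1-[2-iodo-3,5-dimethoxy-6-(triisopropylsilyloxy)phenyl]-5-[(1R,3R)-1,3-dimethyl-2-methylidenecyclohexyl]-3-methylpent-1-en-3-ol F6. Ullmann-type intramolecular etherification (CuI, 3,4,7,8-tetramethyl-1,10-phenanthroline, Cs2CO3, toluene, 110 °C) then closes the ring to 26, again without touching the C2–O bond.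

**Further compounds**
F1 | step 4 | 3-[(1R,3R)-1,3-dimethyl-2-oxocyclohexyl]propanoic acid | O=C1[C@H](C)CCC[C@]1(C)CCC(=O)O
F2 | step 4 | methyl 3-[(1R,3R)-1,3-dimethyl-2-oxocyclohexyl]propanoate | O=C1[C@H](C)CCC[C@]1(C)CCC(=O)OC
F3 | step 4 | methyl 3-[(1R,3R)-1,3-dimethyl-2-methylidenecyclohexyl]propanoate | C=C1[C@H](C)CCC[C@]1(C)CCC(=O)OC
F4 | step 4 | 3-[(1R,3R)-1,3-dimethyl-2-methylidenecyclohexyl]propanal | C=C1[C@H](C)CCC[C@]1(C)CCC=O
F5 | step 6 | (2R,6R)-2-(but-3-yn-1-yl)-2,6-dimethyl-1-[(trimethylsilyl)methyl]cyclohexan-1-ol (C1 epimers) | OC1(C[Si](C)(C)C)[C@H](C)CCC[C@]1(C)CCC#C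
F6 | step 16 | (1Z,3S)-1-[2-iodo-3,5-dimethoxy-6-(triisopropylsilyloxy)phenyl]-5-[(1R,3R)-1,3-dimethyl-2-methylidenecyclohexyl]-3-methylpent-1-en-3-ol | C=C1[C@H](C)CCC[C@]1(C)CC[C@@](O)(C)/C=C\c1c(I)c(OC)cc(OC)c1O[Si](C(C)C)(C(C)C)C(C)C
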